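**Retrosynthetic overview**

1. The last C–C bond made is the C(sp2)–C(sp3) bond between the methyl-bearing alkene carbon (C10) and the neighbouring chain CH2 (C9). It is cut so that both carbons become electrophiles: an (E)-alkenyl iodide holding both furan rings, and a primary alkyl iodide holding the ketone, the O-silylated chlorohydrin and all three stereocentres. A nickel-catalysed reductive cross-electrophile coupling joins them, and desilylation follows.
2. Enabling feature: C9 ends an unbranched (CH2)3 spacer, two CH2 groups away from the C6 methyl stereocentre, so it can pass through a free primary radical at no stereochemical cost. C10 is an sp2 carbon whose E geometry is held in a configurationally stable alkenyl–nickel bond. The only other C–halogen bond is the stronger secondary C2–Cl, and the two furan rings are spectators.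
3. The alkyl iodide comes from a Weinreb ketone synthesis between an Evans-derived (R)-2-methylpent-4-enyl unit (C6) and an L-threonine-derived C4 amide. The terminal alkene is then converted into the primary iodide.
4. C2 and C3 come from L-threonine by way of the bromohydrin, the cis-oxirane and chloride opening at the methyl-bearing carbon, with one inversion at each carbon. The alkenyl iodide comes from 4-bromofurfural by Negishi coupling with pent-3-ynylzinc, addition of 3-furyllithium, deoxygenation and hydrozirconation–iodination.
5. Rings: both furan rings are bought intact and never rebuilt. The only ring formed is the temporary oxirane (step 8), which is opened in step 9.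

Key step: step 17

Assumption: all starting materials and all unnumbered reagents are taken as catalogue compounds; L-threonine and the (S)-benzyloxazolidinone are the only sources of chirality.

**Step 1**
Reactants: 1 pent-3-yn-1-ol
Product: 2 5-iodopent-2-yne
Conditions: I2, PPh3, imidazole, CH2Cl2, 0 °C to rt
Reagents that add atoms: iodine, II
Why: Appel-type iodination in which the primary alcohol is activated as an oxyphosphonium ion and displaced by iodide in an SN2 step that leaves the internal alkyne untouched.

**Step 2**
Reactants: 2 5-iodopent-2-yne; 3 4-bromofuran-2-carbaldehyde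
Product: 5 4-(pent-3-yn-1-yl)furan-2-carbaldehyde, via pent-3-yn-1-ylzinc iodide 4 (not isolated)
Conditions: Zn dust, LiCl, THF, 40 °C; then 3, Pd(OAc)2 (2 mol %), SPhos (4 mol %), THF, rt
Reagents that add atoms: none
Why: Direct zinc insertion followed by a Negishi sp3–sp2 coupling, in which the formyl group readies the furan C4–Br bond for oxidative addition, the alkylzinc iodide does not add to the aldehyde, and the bulky biarylphosphine favours reductive elimination over β-hydride elimination.

**Step 3**
Reactants: 6 3-bromofuran; 5 4-(pent-3-yn-1-yl)furan-2-carbaldehyde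
Product: 8 (furan-3-yl)[4-(pent-3-yn-1-yl)furan-2-yl]methanol (racemic), via furan-3-yllithium 7 (not isolated)
Conditions: n-BuLi, THF, −78 °C; then 5, −78 °C; H2O
Reagents that add atoms: none
Why: Bromine–lithium exchange and 1,2-addition, in which furan-3-yllithium keeps its position at −78 °C and adds to the aldehyde, and the new carbinol centre may form as a racemate because step 4 erases it.

**Step 4**
Reactants: 8 (furan-3-yl)[4-(pent-3-yn-1-yl)furan-2-yl]methanol
Product: 9 2-(furan-3-ylmethyl)-4-(pent-3-yn-1-yl)furan
Conditions: Et3SiH (excess), CF3CO2H, CH2Cl2, −30 to 0 °C (acid added last)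
Reagents that add atoms: none
Why: Ionic hydrogenation in which acid ionises the doubly furyl-stabilised carbinol at low temperature and the excess silane traps the cation as the CH2 bridge before a furan ring of a second molecule can attack it, while the alkyne is inert.

**Step 5**
Reactants: 9 2-(furan-3-ylmethyl)-4-(pent-3-yn-1-yl)furan
Product: 11 2-(furan-3-ylmethyl)-4-[(3E)-4-iodopent-3-en-1-yl]furan, via alkenylzirconocene chloride 10 (not isolated)
Conditions: Cp2ZrHCl (2.2 equiv), THF, 50 °C, dark; then I2, THF, −20 °C
Reagents that add atoms: iodine, II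
Why: Hydrozirconation–iodinolysis in which Zr–H adds syn to the alkyne, the excess of Schwartz reagent lets the two regioisomeric alkenylzirconocenes equilibrate towards the one with zirconium on the less hindered methyl-bearing carbon, and iodine cleaves the C–Zr bond with retention to fix the E geometry.

**Step 6**
Reactants: 12 L-threonine, (2S,3R)-2-amino-3-hydroxybutanoic acid
Product: 13 (2S,3R)-2-bromo-3-hydroxybutanoic acid
Conditions: NaNO2, 48 % aq HBr, H2O, −5 to 0 °C
Reagents that add atoms: hydrobromic acid, Br
Why: Diazotisation of an α-amino acid in the presence of bromide, in which the carboxylate displaces N2 to give an α-lactone that bromide opens, so two inversions give net retention at C2 and C3 is not touched.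

**Step 7**
Reactants: 13 (2S,3R)-2-bromo-3-hydroxybutanoic acid
Product: 14 (2S,3R)-2-bromo-3-hydroxy-N-methoxy-N-methylbutanamide
Conditions: MeNH(OMe)·HCl, N-methylmorpholine, DCC, CH2Cl2, 0 °C to rt
Reagents that add atoms: N,O-dimethylhydroxylamine hydrochloride, CNOC.Cl
Why: Carbodiimide-mediated amide coupling in which the amine outcompetes the secondary hydroxyl group for the activated acid and neither stereocentre takes part.

**Step 8**
Reactants: 14 (2S,3R)-2-bromo-3-hydroxy-N-methoxy-N-methylbutanamide
Product: 15 (2R,3R)-N-methoxy-N,3-dimethyloxirane-2-carboxamide (cis-oxirane)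
Conditions: K2CO3, MeOH, 0 °C
Reagents that add atoms: none
Why: Intramolecular Williamson etherification (3-exo-tet) in which the C3 alkoxide displaces bromide from the back side, so C2 is inverted, C3 is retained and the threo bromohydrin gives the cis-oxirane.

**Step 9**
Reactants: 15 (2R,3R)-N-methoxy-N,3-dimethyloxirane-2-carboxamide
Product: 16 (2S,3S)-3-chloro-2-hydroxy-N-methoxy-N-methylbutanamide
Conditions: ClTi(OiPr)3 (1.5 equiv), CH2Cl2, 0 °C to rt; aq tartaric acid
Reagents that add atoms: chlorotitanium triisopropoxide, CC(C)O[Ti](Cl)(OC(C)C)OC(C)C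
Why: Titanium(IV)-mediated C3-selective opening of a 2,3-epoxy amide in which titanium bridges the oxirane and amide oxygens, the carbonyl group disfavours charge build-up at C2, and chloride attacks the methyl-bearing C3 in an SN2 sense with inversion to set (3S), while the C2–O bond stays intact (its descriptor changes to S only through CIP ranking).

**Step 10**
Reactants: 16 (2S,3S)-3-chloro-2-hydroxy-N-methoxy-N-methylbutanamide
Product: 17 (2S,3S)-3-chloro-N-methoxy-N-methyl-2-(triethylsilyloxy)butanamide
Conditions: Et3SiCl, imidazole, CH2Cl2, 0 °C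
Reagents that add atoms: chlorotriethylsilane, CC[Si](Cl)(CC)CC
Why: Silyl ether formation under weakly basic conditions that masks the hydroxyl group before the organolithium step and is too mild to re-close the oxirane.

**Step 11**
Reactants: 18 (S)-4-benzyl-3-propanoyloxazolidin-2-one
Product: 20 (S)-4-benzyl-3-[(R)-2-methylpent-4-enoyl]oxazolidin-2-one, via sodium Z-enolate 19 (not isolated)
Conditions: NaHMDS, THF, −78 °C; allyl iodide, −78 to −45 °C
Reagents that add atoms: allyl iodide, C=CCI
Why: Evans asymmetric alkylation in which the chelated sodium Z-enolate is shielded on one face by the benzyl group, so allyl iodide attacks the opposite face and sets the (R) methyl stereocentre.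

**Step 12**
Reactants: 20 (S)-4-benzyl-3-[(R)-2-methylpent-4-enoyl]oxazolidin-2-one
Product: 21 (R)-2-methylpent-4-en-1-ol
Conditions: LiBH4, H2O (1 equiv), Et2O, 0 °C
Reagents that add atoms: none
Why: Reductive cleavage of the N-acyloxazolidinone in which hydride attacks the exocyclic carbonyl group, releases the auxiliary and gives the primary alcohol without touching the α-stereocentre or the alkene.

**Step 13**
Reactants: 21 (R)-2-methylpent-4-en-1-ol
Product: 22 (R)-5-iodo-4-methylpent-1-ene
Conditions: I2, PPh3, imidazole, CH2Cl2, 0 °C
Reagents that add atoms: iodine, II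
Why: Appel-type iodination by SN2 displacement at the primary carbon, which leaves the adjacent stereocentre untouched.

**Step 14**
Reactants: 22 (R)-5-iodo-4-methylpent-1-ene; 17 (2S,3S)-3-chloro-N-methoxy-N-methyl-2-(triethylsilyloxy)butanamide
Product: 25 (2S,3S,6R)-2-chloro-6-methyl-3-(triethylsilyloxy)non-8-en-4-one, via 2-methylpent-4-enyllithium 23 (not isolated), via lithium hemiaminal adduct 24 (not isolated)
Conditions: t-BuLi (2.05 equiv), Et2O–pentane, −78 °C; then 17, −78 °C; AcOH, −78 °C
Reagents that add atoms: none
Why: Iodine–lithium exchange and Weinreb ketone synthesis in which the primary alkyllithium adds to the amide carbonyl at −78 °C faster than it deprotonates, and the chelated adduct holds until the cold acetic acid quench, so over-addition and base-induced loss of HCl should be avoided and all three stereocentres are carried through.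

**Step 15**
Reactants: 25 (2S,3S,6R)-2-chloro-6-methyl-3-(triethylsilyloxy)non-8-en-4-one
Product: 27 (2S,3S,6R)-2-chloro-9-hydroxy-6-methyl-3-(triethylsilyloxy)nonan-4-one, via catechol boronate 26 (not isolated)
Conditions: catecholborane, RhCl(PPh3)3 (3 mol %), THF, 0 °C to rt; then 30 % H2O2, pH 7 phosphate buffer, 0 °C
Reagents that add atoms: hydrogen peroxide, OO
Why: Rhodium-catalysed hydroboration in which catecholborane adds to the terminal C=C (boron on the end carbon) much faster than it reduces a ketone, and buffered peroxide then replaces boron by OH without exposing the β-chloro ketone to base.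

**Step 16**
Reactants: 27 (2S,3S,6R)-2-chloro-9-hydroxy-6-methyl-3-(triethylsilyloxy)nonan-4-one
Product: 28 (2S,3S,6R)-2-chloro-9-iodo-6-methyl-3-(triethylsilyloxy)nonan-4-one
Conditions: I2, PPh3, imidazole, CH2Cl2, 0 °C
Reagents that add atoms: iodine, II
Why: Appel-type iodination of the only free, primary hydroxyl group under imidazole buffering, which the silyl ether, the ketone and the secondary chloride tolerate.

**Step 17**
Reactants: 11 2-(furan-3-ylmethyl)-4-[(3E)-4-iodopent-3-en-1-yl]furan; 28 (2S,3S,6R)-2-chloro-9-iodo-6-methyl-3-(triethylsilyloxy)nonan-4-one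
Product: 29 (2S,3S,6R,10E)-2-chloro-13-[5-(furan-3-ylmethyl)furan-3-yl]-6,10-dimethyl-3-(triethylsilyloxy)tridec-10-en-4-one
Conditions: NiBr2·glyme (10 mol %), 4,4'-di-tert-butyl-2,2'-bipyridine (12 mol %), Mn powder (3 equiv), NaI (0.5 equiv), DMA, 25 °C; 11 in excess (1.5 equiv)
Reagents that add atoms: none
Why: Nickel-catalysed reductive cross-electrophile coupling: bipyridine–Ni(0) inserts into the C(sp2)–I bond of 11 with retention, a Ni(I) iodide abstracts the iodine atom of the primary C–I bond of 28, the alkenyl–Ni(II) complex captures the resulting primary alkyl radical, reductive elimination from Ni(III) forms the C9–C10 bond, and manganese returns Ni(I) to Ni(0). The closest known reaction type is the bipyridine–nickel/Mn or Zn coupling of alkenyl bromides and iodides, 2-halo-2-alkenes included, with unactivated primary alkyl halides. No ring is closed and no stereocentre is created; the E geometry fixed in step 5 is carried over because the alkenyl–nickel bond is configurationally stable, and the radical carbon lies two CH2 groups away from the C6 stereocentre, so C2, C3 and C6 stay untouched. Cross- over homo-coupling is needed and is secured by the different activation modes of the two C–I bonds (two-electron oxidative addition at the sp2 carbon, halogen-atom abstraction at the sp3 carbon) and by an excess of the shorter-route partner 11. Selectivity for the primary C–I over the secondary C2–Cl bond is needed and is secured by the much weaker and more easily reduced C–I bond. Because both carbons enter as electrophiles, no carbanion and no base is present, so the ketone needs no mask and the β-chloro ketone cannot lose HCl by an E1cB path.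

**Step 18**
Reactants: 29 (2S,3S,6R,10E)-2-chloro-13-[5-(furan-3-ylmethyl)furan-3-yl]-6,10-dimethyl-3-(triethylsilyloxy)tridec-10-en-4-one
Product: 30 (2S,3S,6R,10E)-2-chloro-13-[5-(furan-3-ylmethyl)furan-3-yl]-3-hydroxy-6,10-dimethyltridec-10-en-4-one
Conditions: HF·pyridine, pyridine, THF, 0 °C
Reagents that add atoms: none
Why: Fluoride-driven cleavage of the labile triethylsilyl ether under buffered, non-basic conditions that spare the furans, the alkene and the base-sensitive β-chloro-α-hydroxy ketone, so no stereocentre is disturbed.

**Compound list**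

1 | pent-3-yn-1-ol | CC#CCCO | starting material
2 | 5-iodopent-2-yne | CC#CCCI | intermediate
3 | 4-bromofuran-2-carbaldehyde | O=Cc1cc(Br)co1 | starting material
4 | pent-3-yn-1-ylzinc iodide | CC#CCC[Zn]I | intermediate
5 | 4-(pent-3-yn-1-yl)furan-2-carbaldehyde | CC#CCCc1coc(C=O)c1 | intermediate
6 | 3-bromofuran | Brc1ccoc1 | starting material
7 | furan-3-yllithium | [Li]c1ccoc1 | intermediate
8 | (furan-3-yl)[4-(pent-3-yn-1-yl)furan-2-yl]methanol, racemic | CC#CCCc1coc(C(O)c2ccoc2)c1 | intermediate
9 | 2-(furan-3-ylmethyl)-4-(pent-3-yn-1-yl)furan | CC#CCCc1coc(Cc2ccoc2)c1 | intermediate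
10 | chlorobis(cyclopentadienyl)[(2E)-5-[5-(furan-3-ylmethyl)furan-3-yl]pent-2-en-2-yl]zirconium | C/C(=C\CCc1coc(Cc2ccoc2)c1)[Zr](Cl)(C1C=CC=C1)C1C=CC=C1 | intermediate
11 | 2-(furan-3-ylmethyl)-4-[(3E)-4-iodopent-3-en-1-yl]furan | C/C(I)=C\CCc1coc(Cc2ccoc2)c1 | intermediate
12 | L-threonine, (2S,3R)-2-amino-3-hydroxybutanoic acid | C[C@@H](O)[C@H](N)C(=O)O | starting material
13 | (2S,3R)-2-bromo-3-hydroxybutanoic acid | C[C@@H](O)[C@H](Br)C(=O)O | intermediate
14 | (2S,3R)-2-bromo-3-hydroxy-N-methoxy-N-methylbutanamide | C[C@@H](O)[C@H](Br)C(=O)N(C)OC | intermediate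
15 | (2R,3R)-N-methoxy-N,3-dimethyloxirane-2-carboxamide (cis) | CON(C)C(=O)[C@@H]1O[C@@H]1C | intermediate
16 | (2S,3S)-3-chloro-2-hydroxy-N-methoxy-N-methylbutanamide | CON(C)C(=O)[C@H](O)[C@H](C)Cl | intermediate
17 | (2S,3S)-3-chloro-N-methoxy-N-methyl-2-(triethylsilyloxy)butanamide | CON(C)C(=O)[C@H](O[Si](CC)(CC)CC)[C@H](C)Cl | intermediate
18 | (S)-4-benzyl-3-propanoyloxazolidin-2-one | CCC(=O)N1[C@@H](Cc2ccccc2)COC1=O | starting material
19 | sodium (Z)-enolate of 18 | C/C=C(\[O-])N1[C@@H](Cc2ccccc2)COC1=O.[Na+] | intermediate
20 | (S)-4-benzyl-3-[(R)-2-methylpent-4-enoyl]oxazolidin-2-one | C=CC[C@@H](C)C(=O)N1[C@@H](Cc2ccccc2)COC1=O | intermediate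
21 | (R)-2-methylpent-4-en-1-ol | C=CC[C@@H](C)CO | intermediate
22 | (R)-5-iodo-4-methylpent-1-ene | C=CC[C@@H](C)CI | intermediate
23 | (2-methylpent-4-en-1-yl)lithium, same spatial arrangement as 22 (descriptor S by CIP ranking) | C=CC[C@@H](C)C[Li] | intermediate
24 | lithium alkoxide of the N-methoxy-N-methyl hemiaminal from 23 and 17 (new carbon undefined) | C=CC[C@@H](C)CC([O-])(N(C)OC)[C@H](O[Si](CC)(CC)CC)[C@H](C)Cl.[Li+] | intermediate
25 | (2S,3S,6R)-2-chloro-6-methyl-3-(triethylsilyloxy)non-8-en-4-one | C=CC[C@@H](C)CC(=O)[C@H](O[Si](CC)(CC)CC)[C@H](C)Cl | intermediate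
26 | 2-[(4R,7S,8S)-8-chloro-4-methyl-6-oxo-7-(triethylsilyloxy)nonyl]-1,3,2-benzodioxaborole | O1c2ccccc2OB1CCC[C@@H](C)CC(=O)[C@H](O[Si](CC)(CC)CC)[C@H](C)Cl | intermediate
27 | (2S,3S,6R)-2-chloro-9-hydroxy-6-methyl-3-(triethylsilyloxy)nonan-4-one | OCCC[C@@H](C)CC(=O)[C@H](O[Si](CC)(CC)CC)[C@H](C)Cl | intermediate
28 | (2S,3S,6R)-2-chloro-9-iodo-6-methyl-3-(triethylsilyloxy)nonan-4-one | ICCC[C@@H](C)CC(=O)[C@H](O[Si](CC)(CC)CC)[C@H](C)Cl | intermediate
29 | (2S,3S,6R,10E)-2-chloro-13-[5-(furan-3-ylmethyl)furan-3-yl]-6,10-dimethyl-3-(triethylsilyloxy)tridec-10-en-4-one | C/C(=C\CCc1coc(Cc2ccoc2)c1)CCC[C@@H](C)CC(=O)[C@H](O[Si](CC)(CC)CC)[C@H](C)Cl | intermediate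
30 | (2S,3S,6R,10E)-2-chloro-13-[5-(furan-3-ylmethyl)furan-3-yl]-3-hydroxy-6,10-dimethyltridec-10-en-4-one | C/C(=C\CCc1coc(Cc2ccoc2)c1)CCC[C@@H](C)CC(=O)[C@H](O)[C@H](C)Cl | target

**Step count**

Total step count: 18 steps.
Longest linear sequence: 10 steps (12, 13, 14, 15, 16, 17, 25, 27, 28, 29, 30).

**The three steps most likely to fail**

Step 17 (key coupling). Homodimerisation of either iodide, hydrodeiodination of the alkyl radical, or slow radical capture at the hindered methyl-substituted alkenyl–nickel centre may outrun the cross-coupling. The fallback gives up the like-polarity union for a classical nucleophile–electrophile pair.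
- It sets out from 28. Zinc dust (LiCl, THF, 30 °C) inserts into the primary C–I bond to give [(4R,7S,8S)-8-chloro-4-methyl-6-oxo-7-(triethylsilyloxy)nonyl]zinc iodide F1, a reagent that tolerates the ketone, the silyl ether and the secondary chloride.
- A palladium-catalysed Negishi coupling of this reagent with 11 [PdCl2(dppf), THF, rt] keeps the E geometry and comes back to the route at 29.

Step 9 (chloride opening). Poor regioselectivity may arise, with chloride attacking the carbonyl-flanked C2 instead of the methyl-bearing C3, or the cis-oxirane may react sluggishly in the titanium chelate. The fallback replaces the Lewis-acid chelate on the amide by a protic opening of the free glycidic acid.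
- It sets out from 13. KOH (2 equiv, EtOH, 0 °C) closes the oxirane to potassium (2R,3R)-3-methyloxirane-2-carboxylate F2.
- Cold concentrated hydrochloric acid protonates the oxirane, and chloride enters at the carbon remote from the carboxyl group with inversion to give (2S,3S)-3-chloro-2-hydroxybutanoic acid F3, which can be purified by crystallisation.
- A DCC coupling with N,O-dimethylhydroxylamine, as in step 7, comes back to the route at 16.

Step 14 (ketone formation). The alkyllithium may deprotonate the amide α-carbon, with loss of chloride (E1cB) following, in competition with carbonyl addition. The fallback avoids a strongly basic carbanion.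
- It sets out from 17 and 22. DIBAL-H (toluene, −78 °C) reduces 17 to (2S,3S)-3-chloro-2-(triethylsilyloxy)butanal F4.
- CrCl2 with catalytic cobalt phthalocyanine in DMF converts 22 into the non-basic dichloro[(2-methylpent-4-en-1-yl)]chromium(III) F5.
- This reagent adds to the aldehyde in a Nozaki–Hiyama-type reaction to give (2S,3S,6R)-2-chloro-6-methyl-3-(triethylsilyloxy)non-8-en-4-ol F6 as a mixture of carbinol epimers.
- Dess–Martin oxidation erases that centre and comes back to the route at 25.

**Further compounds**

F1 | step 17 | [(4R,7S,8S)-8-chloro-4-methyl-6-oxo-7-(triethylsilyloxy)nonyl]zinc iodide | I[Zn]CCC[C@@H](C)CC(=O)[C@H](O[Si](CC)(CC)CC)[C@H](C)Cl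
F2 | step 9 | potassium (2R,3R)-3-methyloxirane-2-carboxylate | [K+].[O-]C(=O)[C@@H]1O[C@@H]1C
F3 | step 9 | (2S,3S)-3-chloro-2-hydroxybutanoic acid | OC(=O)[C@H](O)[C@H](C)Cl
F4 | step 14 | (2S,3S)-3-chloro-2-(triethylsilyloxy)butanal | O=C[C@H](O[Si](CC)(CC)CC)[C@H](C)Cl
F5 | step 14 | dichloro[(2-methylpent-4-en-1-yl)]chromium(III), same spatial arrangement as 22 | C=CC[C@@H](C)C[Cr](Cl)Cl
F6 | step 14 | (2S,3S,6R)-2-chloro-6-methyl-3-(triethylsilyloxy)non-8-en-4-ol, mixture at C4 | C=CC[C@@H](C)CC(O)[C@H](O[Si](CC)(CC)CC)[C@H](C)Cl
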